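The numbers in the tables were computed on assumed constants; the scatter is artificial.

**Reading time.** A reading at 1.0 h pays if target is still growing then, and the next run hangs on a choice: whether more starting material gives more target.

- eta: starting material 20 mM; partner 80 mM; initiator 1.2 mM; the very flask that is asked about, followed so far
- flask: starting material 20 mM; partner 80.0 mM; initiator 1.2 mM; time 1.0 h

- eta (time / min: target / %, ended chains / %, starting material / %): 1.50: 2.9, 0.8, 96.2; 5.00: 9.2, 2.2, 92.7; 8.00: 10.8, 1.5, 88.3; 12.0: 12.7, 1.6, 85.2; 20.0: 16.0, 1.1, 82.8; 25.0: 15.7, 2.9, 80.3

(scatter of a reading: 1 percentage point)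

- amount of target in the flask at 1.0 h, in percent of the starting material charged
- amount of ended chains in the flask at 1.0 h, in percent of the starting material charged

- a species is counted by the starting material in it: one ended chains counts as two

**Falling rate.** In this flask c(target) rises at 0.368 mM min⁻¹ up to 5.00 min, then at 0.100 mM min⁻¹, then at 0.0600 mM min⁻¹, yet starting material still reads 80.3%. So I reckon in mM and, as my own assumption, take the amount of target reached as independent of the charge of starting material.

**My estimate.** Read off scattered values, those two later rates give a decay time of 17.1 min, shorter than the hour. My reachable target is the late c(target) plus the latest rate times that decay time: 4.20 mM, or 21.0% of this charge, an estimate and not a bound. Summed readings put ended chains at 0.150 per target, which gives 3.15%. I leave the flask the hour and add no starting material.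

**The forecast.** It gives 18.5% of target and 2% of ended chains, since by the hour “the reaction has essentially stopped”.

**The flask.** It gives 19.8% of target, or 3.97 mM against my 4.20 mM, and 5.09% of ended chains, above my 3.15%.

    partner → decomposed reagent (k = 2.00 × 10⁻⁵ s⁻¹)
    starting material + initiating radical → capped initiator + first chain carrier (k = 48000 M⁻¹ s⁻¹)
    2 partner → self-condensation product (k = 0.0510 M⁻¹ s⁻¹)
    initiator → 2 initiating radical (k = 1.90 × 10⁻⁴ s⁻¹)
    first chain carrier → ended carrier (k = 0.180 s⁻¹)
    starting material + second chain carrier → released group + first chain carrier (k = 1300 M⁻¹ s⁻¹)
    2 first chain carrier → ended chains (k = 2.00 × 10⁶ M⁻¹ s⁻¹)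
    partner + first chain carrier → target + second chain carrier (k = 440 M⁻¹ s⁻¹)

**Pair ending.** First chain carriers ending in pairs hold the target down: without that path, this flask reaches 97.0% instead of 19.8%.

**Smaller charge.** With 8.0 mM of starting material, my 4.20 mM means 52.5%. The computed neighbour gives 49.5%, or 3.96 mM.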